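The 2,5-dihydrofuran (O, C5, C6, C7, C8) fused to the cyclohexane (C1–C6) along C5–C6 is treated as one etheno bridge of a 7-oxanorbornadiene. An intramolecular Diels–Alder reaction of a 2,3-dihydrofuro[3,2-b]furan with a tethered terminal alkyne forms C5–C6 and C7–C8 in one operation and closes both rings. Two bonds that the target lacks act as a template: the furan bond C18–C9 holds the C5 methyl precursor and the C8 side-chain precursor cis, and an O3–C18 ether holds the C3 oxygen cis to C18, so the single centre C3, from a resolved epoxide, fixes C5 and C8. Ozonolysis removes the template; two Wittig reactions with a C10 dialdehyde join the C15 end groups.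

Key step: step 8

Remark: atoms carry carotenoid numbers (furanoid half C1–C11 and methyls C16–C19, O3 = oxygen on C3; ε half primed).
Remark: 2,2-dimethylpent-4-enal, 3,4-dibromofuran, (R)-α-ionone and (2E,4E,6E)-2,7-dimethylocta-2,4,6-trienedial are taken as purchasable.

Step 1
Reactants: 1 2,2-dimethylpent-4-enal
Product: 2 3,3-dimethylhex-5-en-1-yne
Conditions: dimethyl (1-diazo-2-oxopropyl)phosphonate, K2CO3, MeOH, 0 °C → rt
Reagents that add atoms: dimethyl (1-diazo-2-oxopropyl)phosphonate, CC(=O)C(=[N+]=[N-])P(=O)(OC)OC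
Why: Ohira–Bestmann homologation of a non-enolisable aldehyde should give the terminal alkyne (later C6≡C7) on the gem-dimethyl carbon C1.

Step 2
Reactants: 2 3,3-dimethylhex-5-en-1-yne
Product: 3 rac-2-(2,2-dimethylbut-3-yn-1-yl)oxirane
Conditions: mCPBA, NaHCO3, CH2Cl2, 0 °C
Reagents that add atoms: mCPBA, OOC(=O)c1cccc(Cl)c1
Why: Prilezhaev epoxidation should take the terminal alkene and spare the much less nucleophilic alkyne.

Step 3
Reactants: 3 rac-2-(2,2-dimethylbut-3-yn-1-yl)oxirane
Product: 4 (S)-2-(2,2-dimethylbut-3-yn-1-yl)oxirane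
Conditions: (S,S)-(salen)Co(OAc) (0.5 mol%; salen = N,N′-bis(3,5-di-tert-butylsalicylidene)-1,2-cyclohexanediamine dianion), H2O (0.55 equiv), THF, 0 °C → rt; distil
Reagents that add atoms: none
Why: hydrolytic kinetic resolution of a terminal epoxide, in which the (S,S) cobalt salen complex should hydrolyse the R epoxide and leave the S epoxide, whose stereocentre becomes C3 of the target and is not touched again.

Step 4
Reactants: 5 3,4-dibromofuran
Product: 7 3-bromo-4-methylfuran, via (4-bromofuran-3-yl)lithium 6 (not isolated)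
Conditions: n-BuLi (1.0 equiv), Et2O, −78 °C; MeI, −78 → −20 °C
Reagents that add atoms: iodomethane, CI
Why: bromine–lithium exchange at one of two equivalent positions and methylation of the 3-furyllithium, kept cold because 3-lithiofurans open on warming, should install the later C19 methyl.

Step 5
Reactants: 7 3-bromo-4-methylfuran
Product: 8 3-methoxy-4-methylfuran
Conditions: NaOMe, CuBr (10 mol%), MeOH/DMF, 100 °C
Reagents that add atoms: sodium methoxide, C[O-].[Na+]
Why: copper-catalysed Ullmann-type methoxylation of a 3-bromofuran is a standard entry to 3-alkoxyfurans.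

Step 6
Reactants: 8 3-methoxy-4-methylfuran; 4 (S)-2-(2,2-dimethylbut-3-yn-1-yl)oxirane
Product: 10 (2S)-1-(3-methoxy-4-methylfuran-2-yl)-4,4-dimethylhex-5-yn-2-ol, via (3-methoxy-4-methylfuran-2-yl)lithium 9 (not isolated)
Conditions: 8 (2.2 equiv), n-BuLi (2.2 equiv), THF, −78 → 0 °C; then 4, 0 °C → rt; H2O
Reagents that add atoms: none
Why: methoxy-directed lithiation at the furan position between the two oxygens and SN2 opening of the epoxide at its CH2 terminus should form C4–C5 without touching C3, the second equivalent of furyllithium holding the alkyne as a lithium acetylide that does not open epoxides without a Lewis acid.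

Step 7
Reactants: 10 (2S)-1-(3-methoxy-4-methylfuran-2-yl)-4,4-dimethylhex-5-yn-2-ol
Product: 11 (2S)-2-(2,2-dimethylbut-3-yn-1-yl)-6-methyl-2,3-dihydrofuro[3,2-b]furan
Conditions: CSA (5 mol%), 4 Å MS, toluene, 60 °C
Reagents that add atoms: none
Why: acid-catalysed enol-ether exchange (protonation of the furan at C5, 5-exo attack of the hydroxyl on the oxocarbenium carbon C18, loss of methanol and re-aromatisation, the manifold by which γ-hydroxy ketones cyclodehydrate to dihydrofurans) should close O3–C18 with retention at C3.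

Step 8
Reactants: 11 (2S)-2-(2,2-dimethylbut-3-yn-1-yl)-6-methyl-2,3-dihydrofuro[3,2-b]furan
Product: 12 furan–alkyne cycloadduct (7-oxanorbornadiene with bridgeheads C5 and C8, etheno bridges C6=C7 and C18=C9, ring C1–C6 fused along C5–C6, O3 linking C3 to C18)
Conditions: toluene (0.01 M), BHT, solid K2CO3, 150 °C, sealed tube
Reagents that add atoms: none
Why: Heating should bring the tethered alkyne C6≡C7 over the furan diene C5=C18–C9=C8 for a concerted, asynchronous [4+2] cycloaddition, the closest known reaction type being the intramolecular Diels–Alder reaction of a furan with an alkyne to a 7-oxanorbornadiene. Bond C5–C6 closes the carbocycle C1–C6 through the four-atom tether C4–C3–C2–C1 (fused mode, tether on the diene terminus), and bond C7–C8 completes the 2,5-dihydrofuran O–C5–C6=C7–C8 as the new etheno bridge. The alkyne can reach the furan only across the face that carries the C2 arm on C3, so the S centre C3 controls both new centres, C5 (R) and C8 (S). Because C18 and C9 are ring atoms of the same furan and O3 is bonded to C18, the future C5 methyl, the future side chain on C8 and the C3 oxygen are forced onto one face, which is the relative configuration of the target. Regiochemistry is fixed by the tether; the selectivity that matters is cycloaddition against acid-induced opening of the adduct to a phenol, which solid K2CO3 and high dilution should secure, while the donor oxygen on the diene and the gem-dimethyl group should compensate for the unactivated alkyne.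

Step 9
Reactants: 12 furan–alkyne cycloadduct
Product: 14 keto lactone (2-acetyl-4,4-dimethyl-2,4,5,6,7,7a-hexahydro-1-benzofuran-7a-carboxylic acid 6-lactone), via methoxy hydroperoxide 13 (not isolated)
Conditions: O3 (1.0 equiv, titrated solution), NaHCO3, CH2Cl2/MeOH, −78 °C; Me2S, −78 °C → rt; used crude
Reagents that add atoms: ozone, [O-][O+]=O
Why: ozonolysis should cleave the tetrasubstituted enol-ether bond C18=C9 far faster than the trisubstituted C6=C7 (Criegee fragmentation to the lactone carbonyl C18 and the carbonyl oxide at C9, trapped by methanol and reduced), so that the dihydrofuran emerges with the acetyl group on C8 cis to C18.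

Step 10
Reactants: 14 keto lactone
Product: 15 vinyl carbinol lactone (C8 bears C(CH3)(OH)CH=CH2, both C9 epimers)
Conditions: CeCl3, CH2=CHMgBr, THF, −78 °C; aq. NH4Cl
Reagents that add atoms: vinylmagnesium bromide, C=C[Mg]Br
Why: the weakly basic organocerium reagent should add to the methyl ketone at −78 °C without enolising the labile C8–H (α to the ketone, allylic and α to oxygen) and without attacking the lactone, the new carbinol centre at C9 being irrelevant because C9 becomes sp2.

Step 11
Reactants: 15 vinyl carbinol lactone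
Product: 18 bis-silyl ether acid (C3–OTBS; C9–OTBS; C5–CO2H), via lithium carboxylate 16 (not isolated), via silyl ester 17 (not isolated)
Conditions: LiOH, THF/H2O, rt; evaporate; TBSOTf, 2,6-lutidine, CH2Cl2, 0 °C; K2CO3, MeOH/H2O, rt
Reagents that add atoms: lithium hydroxide, [Li+].[OH-]; tert-butyldimethylsilyl trifluoromethanesulfonate, CC(C)(C)[Si](C)(C)OS(=O)(=O)C(F)(F)F
Why: saponification of the strained bridged lactone, silylation of both hydroxyls and the carboxylate, and selective methanolysis of the silyl ester should free C18 as the acid while O3 and the C9 oxygen are blocked against later attack on C18.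

Step 12
Reactants: 18 bis-silyl ether acid
Product: 19 neopentyl alcohol (C5–CH2OH)
Conditions: LiAlH4, THF, 0 → 40 °C
Reagents that add atoms: none
Why: hydride reduction of the carboxylic acid should give the primary alcohol at C18, which silyl ethers and isolated alkenes survive.

Step 13
Reactants: 19 neopentyl alcohol
Product: 21 (2S,6S,7aR)-6-(tert-butyldimethylsilyloxy)-2-[2-(tert-butyldimethylsilyloxy)but-3-en-2-yl]-4,4,7a-trimethyl-2,4,5,6,7,7a-hexahydro-1-benzofuran, via neopentyl triflate 20 (not isolated)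
Conditions: Tf2O, 2,6-lutidine, CH2Cl2, −78 °C; LiEt3BH, THF, −78 → 0 °C
Reagents that add atoms: none
Why: SN2 displacement of a neopentyl triflate by triethylborohydride, a standard deoxygenation of hindered primary alcohols, should turn C18 into the C5 methyl without a carbanion or radical at C18 that could expel the ring oxygen or add to C6=C7.

Step 14
Reactants: 21 the bis-silyl ether from step 13
Product: 22 [(2E)-3-[(2S,6S,7aR)-6-hydroxy-4,4,7a-trimethyl-2,4,5,6,7,7a-hexahydro-1-benzofuran-2-yl]but-2-en-1-yl]triphenylphosphonium bromide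
Conditions: PPh3·HBr (2.5 equiv), MeOH, rt; crystallise
Reagents that add atoms: triphenylphosphine hydrobromide, [PH+](c1ccccc1)(c1ccccc1)c1ccccc1.[Br-]
Why: in acidic methanol both silyl ethers should be lost, the tertiary vinyl carbinol should ionise to the allyl cation and triphenylphosphine should add at the primary terminus C11 (the vinyl-carbinol route to C15 phosphonium salts), giving mainly the 9E salt under thermodynamic control.

Step 15
Reactants: 23 (R)-α-ionone
Product: 24 ethyl (2E,4E)-3-methyl-5-[(1R)-2,6,6-trimethylcyclohex-2-en-1-yl]penta-2,4-dienoate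
Conditions: (EtO)2P(O)CH2CO2Et, NaH, THF, 0 → 50 °C; separate the 9Z isomer
Reagents that add atoms: triethyl phosphonoacetate, CCOC(=O)CP(=O)(OCC)OCC
Why: Horner–Wadsworth–Emmons olefination of the methyl ketone should give mainly the 9′E dienoate, the centre C6′ being γ to the carbonyl and not acidic enough for the phosphonate anion.

Step 16
Reactants: 24 the dienoate from step 15
Product: 25 ethyl (2E,4E)-3-methyl-5-[(1R)-2,6,6-trimethyl-4-oxocyclohex-2-en-1-yl]penta-2,4-dienoate
Conditions: t-BuOOH, Rh2(cap)4 (0.5 mol%; cap = caprolactamate), K2CO3, CH2Cl2, rt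
Reagents that add atoms: tert-butyl hydroperoxide, CC(C)(C)OO
Why: peroxyl-radical allylic oxidation should take the ring CH2 (C3′) next to the trisubstituted alkene, as α-ionone itself does, the tertiary C6′–H being shielded by the flanking gem-dimethyl and methyl groups.

Step 17
Reactants: 25 the enone from step 16
Product: 26 ethyl (2E,4E)-5-[(1R,4R)-4-hydroxy-2,6,6-trimethylcyclohex-2-en-1-yl]-3-methylpenta-2,4-dienoate
Conditions: (S)-2-methyl-CBS-oxazaborolidine (20 mol%), catecholborane, toluene, −78 °C
Reagents that add atoms: none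
Why: Corey–Bakshi–Shibata reduction with the alkenyl arm as the large group should deliver hydride 1,2 under catalyst control to give the 3′R allylic alcohol, trans to the side chain on C6′.

Step 18
Reactants: 26 the allylic alcohol from step 17
Product: 27 ethyl (2E,4E)-5-[(1R,4R)-4-(tert-butyldimethylsilyloxy)-2,6,6-trimethylcyclohex-2-en-1-yl]-3-methylpenta-2,4-dienoate
Conditions: TBSCl, imidazole, DMF, rt
Reagents that add atoms: tert-butyldimethylsilyl chloride, CC(C)(C)[Si](C)(C)Cl
Why: silylation should protect the acid-labile ring allylic alcohol through the phosphonium salt formation and both Wittig reactions.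

Step 19
Reactants: 27 the silyl ether ester from step 18
Product: 28 (2E,4E)-5-[(1R,4R)-4-(tert-butyldimethylsilyloxy)-2,6,6-trimethylcyclohex-2-en-1-yl]-3-methylpenta-2,4-dien-1-ol
Conditions: i-Bu2AlH, CH2Cl2, −78 °C
Reagents that add atoms: none
Why: 1,2-reduction of the dienoate by the aluminium hydride should give the primary allylic alcohol and leave the silyl ether.

Step 20
Reactants: 28 the dienol from step 19
Product: 31 [(2E,4E)-5-[(1R,4R)-4-(tert-butyldimethylsilyloxy)-2,6,6-trimethylcyclohex-2-en-1-yl]-3-methylpenta-2,4-dien-1-yl]triphenylphosphonium bromide, via allylic mesylate 29 (not isolated), via allylic bromide 30 (not isolated)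
Conditions: MsCl, Et3N, THF, −40 °C; LiBr, −40 → 0 °C; then PPh3, rt
Reagents that add atoms: lithium bromide, [Li+].[Br-]; triphenylphosphine, c1ccc(cc1)P(c1ccccc1)c1ccccc1
Why: mesylation, bromide exchange and quaternisation under neutral conditions should give the C15 salt without ionising the allylic silyl ether in the ring.

Step 21
Reactants: 31 the ε-end phosphonium bromide; 32 (2E,4E,6E)-2,7-dimethylocta-2,4,6-trienedial
Product: 34 (2E,4E,6E,8E,10E,12E)-13-[(1R,4R)-4-(tert-butyldimethylsilyloxy)-2,6,6-trimethylcyclohex-2-en-1-yl]-2,7,11-trimethyltrideca-2,4,6,8,10,12-hexaenal, via phosphorus ylide 33 (not isolated)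
Conditions: NaOMe, MeOH/CH2Cl2, 0 °C → rt, 32 (3 equiv); then heptane, 80 °C
Reagents that add atoms: none
Why: Wittig reaction of the allylic ylide with an excess of the dialdehyde should form C11′=C12′ on one side only, and heating should equilibrate the new double bond to E.

Step 22
Reactants: 22 the furanoid phosphonium bromide; 34 the C25 aldehyde
Product: 36 3′-O-(tert-butyldimethylsilyl) ether of the target, via phosphorus ylide 35 (not isolated)
Conditions: NaOMe (2.2 equiv), MeOH/CH2Cl2, 0 °C → rt; then EtOH, 70 °C, dark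
Reagents that add atoms: none
Why: the second Wittig reaction should form C11=C12 and complete the C40 chain, the free C3 hydroxyl being tolerated as in hydroxylated C15 salts, and heating should bring the new double bond to E.

Step 23
Reactants: 36 the silyl ether of the target
Product: 37 (3S,5R,8S,3′R,6′R)-5,8-epoxy-5,8-dihydro-β,ε-carotene-3,3′-diol
Conditions: TBAF, THF, 0 °C → rt
Reagents that add atoms: none
Why: fluoride desilylation is neutral to slightly basic and should free the allylic C3′ hydroxyl without ionising it or the furanoid ether.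

Compound list
1 | 2,2-dimethylpent-4-enal | O=CC(C)(C)CC=C | starting material
2 | 3,3-dimethylhex-5-en-1-yne | C#CC(C)(C)CC=C | intermediate
3 | rac-2-(2,2-dimethylbut-3-yn-1-yl)oxirane | C#CC(C)(C)CC1CO1 | intermediate
4 | (S)-2-(2,2-dimethylbut-3-yn-1-yl)oxirane | C#CC(C)(C)C[C@H]1CO1 | intermediate
5 | 3,4-dibromofuran | Brc1cocc1Br | starting material
6 | (4-bromofuran-3-yl)lithium | [Li]c1cocc1Br | intermediate
7 | 3-bromo-4-methylfuran | Cc1cocc1Br | intermediate
8 | 3-methoxy-4-methylfuran | COc1cocc1C | intermediate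
9 | (3-methoxy-4-methylfuran-2-yl)lithium | [Li]c1occ(C)c1OC | intermediate
10 | (2S)-1-(3-methoxy-4-methylfuran-2-yl)-4,4-dimethylhex-5-yn-2-ol | C#CC(C)(C)C[C@H](O)Cc1occ(C)c1OC | intermediate
11 | (2S)-2-(2,2-dimethylbut-3-yn-1-yl)-6-methyl-2,3-dihydrofuro[3,2-b]furan | C#CC(C)(C)C[C@H]1Cc2occ(C)c2O1 | intermediate
12 | furan–alkyne cycloadduct: 7-oxanorbornadiene, bridgeheads C5 and C8, bridges C6=C7 and C18=C9 (CH3 on C9), ring C1–C6 fused along C5–C6, O3 linking C3 and C18; C3, C5, C8 as in the target | CC1(C)C[C@H]2C[C@@]34O[C@@H](C=C13)C(C)=C4O2 | intermediate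
13 | methoxy hydroperoxide: as 14 with C9 as C(CH3)(OCH3)(OOH) | CC1(C)C[C@H]2C[C@]3(O[C@@H](C=C13)C(C)(OC)OO)C(=O)O2 | intermediate
14 | keto lactone: 2-acetyl-4,4-dimethyl-2,4,5,6,7,7a-hexahydro-1-benzofuran-7a-carboxylic acid 6-lactone, acetyl cis to the lactone carbonyl | CC1(C)C[C@H]2C[C@]3(O[C@@H](C=C13)C(C)=O)C(=O)O2 | intermediate
15 | vinyl carbinol lactone: as 14 with 2-(2-hydroxybut-3-en-2-yl) in place of acetyl, both C9 epimers | CC1(C)C[C@H]2C[C@]3(O[C@@H](C=C13)C(C)(O)C=C)C(=O)O2 | intermediate
16 | lithium 6-hydroxy-2-(2-hydroxybut-3-en-2-yl)-4,4-dimethyl-2,4,5,6,7,7a-hexahydro-1-benzofuran-7a-carboxylate, ring centres as in 22 | CC1(C)C[C@H](O)C[C@]2(O[C@@H](C=C12)C(C)(O)C=C)C(=O)[O-].[Li+] | intermediate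
17 | tert-butyldimethylsilyl ester of 18 | CC1(C)C[C@H](O[Si](C)(C)C(C)(C)C)C[C@]2(O[C@@H](C=C12)C(C)(O[Si](C)(C)C(C)(C)C)C=C)C(=O)O[Si](C)(C)C(C)(C)C | intermediate
18 | 6-(tert-butyldimethylsilyloxy)-2-[2-(tert-butyldimethylsilyloxy)but-3-en-2-yl]-4,4-dimethyl-2,4,5,6,7,7a-hexahydro-1-benzofuran-7a-carboxylic acid, ring centres as in 22 | CC1(C)C[C@H](O[Si](C)(C)C(C)(C)C)C[C@]2(O[C@@H](C=C12)C(C)(O[Si](C)(C)C(C)(C)C)C=C)C(=O)O | intermediate
19 | [6-(tert-butyldimethylsilyloxy)-2-[2-(tert-butyldimethylsilyloxy)but-3-en-2-yl]-4,4-dimethyl-2,4,5,6,7,7a-hexahydro-1-benzofuran-7a-yl]methanol, ring centres as in 22 | CC1(C)C[C@H](O[Si](C)(C)C(C)(C)C)C[C@]2(O[C@@H](C=C12)C(C)(O[Si](C)(C)C(C)(C)C)C=C)CO | intermediate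
20 | trifluoromethanesulfonate of 19 | CC1(C)C[C@H](O[Si](C)(C)C(C)(C)C)C[C@]2(O[C@@H](C=C12)C(C)(O[Si](C)(C)C(C)(C)C)C=C)COS(=O)(=O)C(F)(F)F | intermediate
21 | (2S,6S,7aR)-6-(tert-butyldimethylsilyloxy)-2-[2-(tert-butyldimethylsilyloxy)but-3-en-2-yl]-4,4,7a-trimethyl-2,4,5,6,7,7a-hexahydro-1-benzofuran | CC1(C)C[C@H](O[Si](C)(C)C(C)(C)C)C[C@]2(O[C@@H](C=C12)C(C)(O[Si](C)(C)C(C)(C)C)C=C)C | intermediate
22 | [(2E)-3-[(2S,6S,7aR)-6-hydroxy-4,4,7a-trimethyl-2,4,5,6,7,7a-hexahydro-1-benzofuran-2-yl]but-2-en-1-yl]triphenylphosphonium bromide | CC1(C)C[C@H](O)C[C@]2(O[C@@H](C=C12)/C(C)=C/C[P+](c3ccccc3)(c3ccccc3)c3ccccc3)C.[Br-] | intermediate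
23 | (R)-α-ionone | CC1=CCCC(C)(C)[C@H]1/C=C/C(C)=O | starting material
24 | ethyl (2E,4E)-3-methyl-5-[(1R)-2,6,6-trimethylcyclohex-2-en-1-yl]penta-2,4-dienoate | CC1=CCCC(C)(C)[C@H]1/C=C/C(C)=C/C(=O)OCC | intermediate
25 | ethyl (2E,4E)-3-methyl-5-[(1R)-2,6,6-trimethyl-4-oxocyclohex-2-en-1-yl]penta-2,4-dienoate | CC1=CC(=O)CC(C)(C)[C@H]1/C=C/C(C)=C/C(=O)OCC | intermediate
26 | ethyl (2E,4E)-5-[(1R,4R)-4-hydroxy-2,6,6-trimethylcyclohex-2-en-1-yl]-3-methylpenta-2,4-dienoate | CC1=C[C@H](O)CC(C)(C)[C@H]1/C=C/C(C)=C/C(=O)OCC | intermediate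
27 | ethyl (2E,4E)-5-[(1R,4R)-4-(tert-butyldimethylsilyloxy)-2,6,6-trimethylcyclohex-2-en-1-yl]-3-methylpenta-2,4-dienoate | CC1=C[C@H](O[Si](C)(C)C(C)(C)C)CC(C)(C)[C@H]1/C=C/C(C)=C/C(=O)OCC | intermediate
28 | (2E,4E)-5-[(1R,4R)-4-(tert-butyldimethylsilyloxy)-2,6,6-trimethylcyclohex-2-en-1-yl]-3-methylpenta-2,4-dien-1-ol | CC1=C[C@H](O[Si](C)(C)C(C)(C)C)CC(C)(C)[C@H]1/C=C/C(C)=C/CO | intermediate
29 | methanesulfonate of 28 | CC1=C[C@H](O[Si](C)(C)C(C)(C)C)CC(C)(C)[C@H]1/C=C/C(C)=C/COS(C)(=O)=O | intermediate
30 | bromide corresponding to 28 | CC1=C[C@H](O[Si](C)(C)C(C)(C)C)CC(C)(C)[C@H]1/C=C/C(C)=C/CBr | intermediate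
31 | [(2E,4E)-5-[(1R,4R)-4-(tert-butyldimethylsilyloxy)-2,6,6-trimethylcyclohex-2-en-1-yl]-3-methylpenta-2,4-dien-1-yl]triphenylphosphonium bromide | CC1=C[C@H](O[Si](C)(C)C(C)(C)C)CC(C)(C)[C@H]1/C=C/C(C)=C/C[P+](c2ccccc2)(c2ccccc2)c2ccccc2.[Br-] | intermediate
32 | (2E,4E,6E)-2,7-dimethylocta-2,4,6-trienedial | O=C/C(C)=C/C=C/C=C(\C)C=O | starting material
33 | triphenylphosphonium ylide of 31 | CC1=C[C@H](O[Si](C)(C)C(C)(C)C)CC(C)(C)[C@H]1/C=C/C(C)=C/C=P(c2ccccc2)(c2ccccc2)c2ccccc2 | intermediate
34 | (2E,4E,6E,8E,10E,12E)-13-[(1R,4R)-4-(tert-butyldimethylsilyloxy)-2,6,6-trimethylcyclohex-2-en-1-yl]-2,7,11-trimethyltrideca-2,4,6,8,10,12-hexaenal | CC1=C[C@H](O[Si](C)(C)C(C)(C)C)CC(C)(C)[C@H]1/C=C/C(C)=C/C=C/C(C)=C/C=C/C=C(C)/C=O | intermediate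
35 | triphenylphosphonium ylide of 22 | CC1(C)C[C@H](O)C[C@]2(O[C@@H](C=C12)/C(C)=C/C=P(c3ccccc3)(c3ccccc3)c3ccccc3)C | intermediate
36 | 3′-O-(tert-butyldimethylsilyl) ether of 37 | CC1=C[C@H](O[Si](C)(C)C(C)(C)C)CC(C)(C)[C@H]1/C=C/C(C)=C/C=C/C(C)=C/C=C/C=C(C)/C=C/C=C(\C)[C@@H]1C=C2C(C)(C)C[C@H](O)C[C@@]2(C)O1 | intermediate
37 | (3S,5R,8S,3′R,6′R)-5,8-epoxy-5,8-dihydro-β,ε-carotene-3,3′-diol | CC1=C[C@H](O)CC(C)(C)[C@H]1/C=C/C(C)=C/C=C/C(C)=C/C=C/C=C(C)/C=C/C=C(\C)[C@@H]1C=C2C(C)(C)C[C@H](O)C[C@@]2(C)O1 | target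

Total step count: 23. Longest linear sequence: 14 steps (steps 1–3, 6–14, 22, 23).

Steps most likely to fail

Step 8. The unactivated alkyne may react so slowly that thermal decomposition of the electron-rich furan, or opening of the adduct to a phenol, outruns cycloaddition. The fallback sets out from 11. Deprotonation of the alkyne with n-BuLi should give the lithium acetylide F1, and p-toluenesulfonyl fluoride should convert it into the alkynyl sulfone F2, a far stronger dienophile that should undergo the same intramolecular cycloaddition near 60 °C to the 7-sulfonyl cycloadduct F3. Reduction of the vinyl sulfone with Na(Hg) in buffered MeOH should then remove the sulfonyl group and rejoin the route at 12.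

Step 9. Ozone may also attack the strained C6=C7 bond, or the β,γ-unsaturated ketone may lose its C8 configuration by enolisation during work-up. The fallback sets out from 12. Dimethyldioxirane at −78 °C should epoxidise only the enol ether to the alkoxy epoxide F4, which wet THF should open to the hemiketal diol F5. Periodic acid should then cleave the C18–C9 glycol under non-basic conditions and return to 14.

Step 13. Hydride attack at the neopentyl carbon may be slow enough for the silyl ether oxygen on C3 to displace the triflate with loss of silicon, or for the triflate to ionise and rearrange. The fallback sets out from 19 and replaces the polar displacement by a radical one. 1,1′-Thiocarbonyldiimidazole and DMAP should give the thiocarbonylimidazolide F6. Bu3SnH, AIBN and catalytic PhSeSePh in benzene at 80 °C (Barton–McCombie deoxygenation) should then give 21, the benzeneselenol formed in the flask quenching the primary radical before it can add to C6=C7.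

Further compounds
F1 | step 8 | lithium acetylide of 11 | [Li]C#CC(C)(C)C[C@H]1Cc2occ(C)c2O1
F2 | step 8 | (2S)-2-[2,2-dimethyl-4-(4-methylbenzenesulfonyl)but-3-yn-1-yl]-6-methyl-2,3-dihydrofuro[3,2-b]furan | Cc1ccc(cc1)S(=O)(=O)C#CC(C)(C)C[C@H]1Cc2occ(C)c2O1
F3 | step 8 | 7-(4-methylbenzenesulfonyl) derivative of cycloadduct 12 | CC1(C)C[C@H]2C[C@@]34O[C@@H](C(=C13)S(=O)(=O)c1ccc(C)cc1)C(C)=C4O2
F4 | step 9 | C18–C9 epoxide of cycloadduct 12 | CC1(C)C[C@H]2C[C@@]34O[C@@H](C=C13)C5(C)OC45O2
F5 | step 9 | hemiketal diol (C18–OH, C9–OH) from F4 | CC1(C)C[C@H]2C[C@@]34O[C@@H](C=C13)C(C)(O)C4(O)O2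
F6 | step 13 | O-imidazolylthiocarbonyl derivative of 19 | CC1(C)C[C@H](O[Si](C)(C)C(C)(C)C)C[C@]2(O[C@@H](C=C12)C(C)(O[Si](C)(C)C(C)(C)C)C=C)COC(=S)n1ccnc1
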